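In its first 50.0 min the midnight flask reached 20.4% product. That is a turnover rate (turnover frequency) of 83.2 h⁻¹, the product made per hour, on average over that stretch, for each unit of free catalyst charged, and it is a reading with the scatter of the readings.

the same everywhere: free catalyst 0.10 mM

| flask | starting material | reagent | protic impurity | remark |
|---|---|---|---|---|
| midnight | 34 mM | 17 mM | 3.4 mM | the very flask that is asked about, followed so far |
| dawn | 17 mM | 17 mM | 3.4 mM | run made earlier |
| flask | 34 mM | 17.0 mM | 3.40 mM |  |

midnight run (percent of the starting material charged): time / min: product / % = 3.00: 1.2; 10.0: 4.2; 15.0: 6.5; 25.0: 10.9; 40.0: 16.7; 50.0: 20.4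

dawn run (percent of the starting material charged): time / h: product / % = 0.500: 16.6; 1.00: 28.8; 1.33: 40.8; 2.00: 52.1; 2.50: 60.5; 3.00: 63.8

(readings scatter by 1 percentage point)

- factor on the rate of making product when 50% of the starting material are converted if free catalyst is charged twice over
- factor on the rate when 50% of the starting material are converted if free catalyst is charged at 0.020 mM instead

- no earlier run changes the charge of free catalyst; that part of a forecast is a guess

No run had changed the catalyst, so I used a bench rule of thumb: with the other charges held and at the same conversion, the turnover rate stays put when the catalyst charge moves, and on a logarithmic scale the rate moves as many powers of ten as that charge. Doubling is 0.301 of a power of ten up, and going down to 0.020 mM is 0.699 down. My reckoning was therefore factors of 2 and 0.200.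

The rule has a border, since it needs reagent left to turn over. Reagent over starting material in the midnight flask is 50.0% of the charge. If each product costs one reagent, which makes reagent the limiting reagent, and the protic impurity takes starting material one for one, the impurity adds 10.0%, and conversion in the midnight flask ends near 60.0%. The asked 50% is less than that, so I kept the rule, though close to its border.

The forecast gave 1.8 and 0.28, with the words “A saturated cycle suggests near first order”. Its second factor is higher than mine.

The flask gave 2.00 and 0.200.

    starting material + free catalyst → catalyst intermediate A (k = 120 M⁻¹ min⁻¹)
    reagent + catalyst intermediate A → catalyst intermediate B (k = 2700 M⁻¹ min⁻¹)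
    catalyst intermediate B ⇌ by-product + catalyst intermediate C (K = 0.0350 M, k = 16.0 min⁻¹)
    catalyst intermediate C → free catalyst + product (k = 3.40 min⁻¹)
    starting material + protic impurity → quenched substrate (k = 3.80 M⁻¹ min⁻¹)

At 1.84 h, with 50% of the starting material converted, the flask made product at 5.61 mM h⁻¹, and catalyst intermediate C held 27.5% of the catalyst. Its turnover rate at that moment was 56.1 h⁻¹, lower than my early average reading of 83.2 h⁻¹. In the flask charged with 0.020 mM, the rate at that conversion was 1.12 mM h⁻¹, which gives a turnover rate of 56.1 h⁻¹, and free catalyst made up 45.8% of its catalyst.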